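Germacrane numbering: carbocycle C1–C10, lactone ring O–C6–C7–C11–C12. The plan cuts the ten-membered ring between vinylic C1 of the Z-C1=C10 alkene and methylene C2. In one flask the key step hydroborates the terminal C2=C3 vinyl group of a 2-substituted 1,3-diene and cross-couples the primary borane with a Z-alkenyl chloride at C1. This closes the carbocycle, unmasks the C2–C3 bridge and leaves both ring alkenes with their final geometry. It exploits the cis fusion at C6/C7, which holds both arms on one face of the lactone ring. The precursor is an all-cis butyrolactone bearing the dienyl arm, the chloroalkenyl arm and the complete, silyl-protected ester side chain.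

Key step: step 15

Remark: germacrane numbers (C1–C15) are used for all intermediates. Compounds 1, 6, 8, 14, 15, 21 and 22 are assumed to be commercial.

Step 1
Reactants: 1 tert-butyldimethyl(prop-2-yn-1-yloxy)silane
Product: 2 methyl 4-[(tert-butyldimethylsilyl)oxy]but-2-ynoate
Conditions: n-BuLi, THF, −78 °C; ClCO2Me, −78 → 0 °C
Reagents that add atoms: methyl chloroformate COC(=O)Cl
Why: Acetylide acylation, in which the lithium acetylide is C-acylated cleanly by the chloroformate and the silyl ether is inert; no stereocenter is formed.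

Step 2
Reactants: 2 methyl 4-[(tert-butyldimethylsilyl)oxy]but-2-ynoate
Product: 3 methyl (2Z)-3-{[(tert-butyldimethylsilyl)oxy]methyl}penta-2,4-dienoate
Conditions: CH2=CHMgBr, CuI, THF, −78 °C; add 2, −78 °C; sat. aq. NH4Cl at −78 °C
Reagents that add atoms: vinylmagnesium bromide C=C[Mg]Br
Why: Syn-carbocupration of an ynoate places vinyl and copper cis, and protonation at −78 °C before the alkenylcopper can isomerize should fix the geometry with CO2Me (future C6) cis to CH2OTBS (C15) and trans to the vinyl group (C3).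

Step 3
Reactants: 3 methyl (2Z)-3-{[(tert-butyldimethylsilyl)oxy]methyl}penta-2,4-dienoate
Product: 4 (2Z)-3-{[(tert-butyldimethylsilyl)oxy]methyl}penta-2,4-dien-1-ol
Conditions: DIBAL-H (2.2 equiv), CH2Cl2, −78 °C; Rochelle salt
Reagents that add atoms: none
Why: 1,2-Reduction of a conjugated ester with DIBAL-H gives the allylic alcohol without touching the diene, its geometry or the silyl ether.

Step 4
Reactants: 4 (2Z)-3-{[(tert-butyldimethylsilyl)oxy]methyl}penta-2,4-dien-1-ol
Product: 5 (2Z)-3-{[(tert-butyldimethylsilyl)oxy]methyl}penta-2,4-dienal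
Conditions: MnO2, CH2Cl2, 23 °C
Reagents that add atoms: none
Why: Allylic oxidation with MnO2 is neutral and heterogeneous, so the enal geometry should be retained.

Step 5
Reactants: 6 dimethyl (2S)-2-methylbutanedioate
Product: 7 (3S)-4-methoxy-3-methyl-4-oxobutanoic acid
Conditions: LiOH (1.0 equiv), THF–H2O, 0 °C; then 1 M HCl
Reagents that add atoms: lithium hydroxide [Li+].[OH-]
Why: Regioselective saponification, in which the ester next to CH2 is less hindered than the α-branched one; the chiral-pool centre C11 should survive at 0 °C.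

Step 6
Reactants: 7 (3S)-4-methoxy-3-methyl-4-oxobutanoic acid; 8 (4R)-4-benzyl-1,3-thiazolidine-2-thione
Product: 9 methyl (2S)-4-[(4R)-4-benzyl-2-sulfanylidene-1,3-thiazolidin-3-yl]-2-methyl-4-oxobutanoate
Conditions: DCC, DMAP (cat.), CH2Cl2, 0 → 23 °C
Reagents that add atoms: none
Why: Carbodiimide (Steglich-type) N-acylation of the thiazolidinethione is standard and does not touch C11.

Step 7
Reactants: 9 methyl (2S)-4-[(4R)-4-benzyl-2-sulfanylidene-1,3-thiazolidin-3-yl]-2-methyl-4-oxobutanoate; 5 (2Z)-3-{[(tert-butyldimethylsilyl)oxy]methyl}penta-2,4-dienal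
Product: 12 (4R)-4-benzyl-3-{[(2R,3R,4S)-2-[(1Z)-2-{[(tert-butyldimethylsilyl)oxy]methyl}buta-1,3-dien-1-yl]-4-methyl-5-oxooxolan-3-yl]carbonyl}-1,3-thiazolidine-2-thione (all-cis lactone imide), via silylated anti-aldol adduct 10 (not isolated), via free anti-aldol adduct 11 (not isolated)
Conditions: MgBr2·OEt2 (0.2 equiv), Et3N, TMSCl, EtOAc, 23 °C; then PPTS (cat.), MeOH–CH2Cl2, 23 °C
Reagents that add atoms: none
Why: In this magnesium-halide-catalysed direct anti-aldol of an N-acylthiazolidinethione (soft enolization, silyl trapping), the (R)-benzyl auxiliary and the resident C11 centre (attack anti to CO2Me with C11–H eclipsing the enolate) should direct C6–C7 bond formation to the same face, the anti topology sets C6, and desilylation–lactonization of an anti adduct can only give the cis C6/C7 lactone.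

Step 8
Reactants: 12 all-cis lactone imide
Product: 13 (2R,3R,4S)-2-[(1Z)-2-{[(tert-butyldimethylsilyl)oxy]methyl}buta-1,3-dien-1-yl]-4-methyl-5-oxooxolane-3-carbaldehyde
Conditions: DIBAL-H (1.05 equiv), CH2Cl2, −78 °C; pH 7 buffer, Rochelle salt; used crude
Reagents that add atoms: none
Why: Reductive cleavage of an N-acylthiazolidinethione to the aldehyde, in which the thioimide carbonyl is far more electrophilic than the lactone, the aluminium hemiaminal blocks over-reduction, and a neutral work-up should keep C7 intact.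

Step 9
Reactants: 14 prop-1-en-2-ylboronic acid; 15 (1S,2S)-1,2-dicyclohexylethane-1,2-diol
Product: 16 (4S,5S)-4,5-dicyclohexyl-2-(prop-1-en-2-yl)-1,3,2-dioxaborolane
Conditions: MgSO4, Et2O, 23 °C
Reagents that add atoms: none
Why: Boronic ester condensation, driven by removal of water; the diol centres are untouched.

Step 10
Reactants: 16 (4S,5S)-4,5-dicyclohexyl-2-(prop-1-en-2-yl)-1,3,2-dioxaborolane
Product: 18 (4S,5S)-2-[(1R)-1-chloro-2-methylprop-2-en-1-yl]-4,5-dicyclohexyl-1,3,2-dioxaborolane, via lithium dichloromethylborate complex 17 (not isolated)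
Conditions: CH2Cl2, n-BuLi, THF, −100 °C; add 16; ZnCl2, −100 → 23 °C
Reagents that add atoms: dichloromethane ClCCl
Why: Matteson homologation, in which (dichloromethyl)lithium adds to boron and the isopropenyl group migrates with loss of one of the two diastereotopic chlorides; the C2-symmetric (S,S)-diol with ZnCl2 assistance dictates that choice and should set the (R) α-chloro centre.

Step 11
Reactants: 13 lactone aldehyde; 18 (R)-α-chloromethallylboronate
Product: 20 (3S,4S,5R)-5-[(1Z)-2-{[(tert-butyldimethylsilyl)oxy]methyl}buta-1,3-dien-1-yl]-4-[(1S,3Z)-4-chloro-1-hydroxy-3-methylbut-3-en-1-yl]-3-methyloxolan-2-one, via borate ester 19 (not isolated)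
Conditions: CH2Cl2 (concentrated), 4 Å molecular sieves, 23 °C; then pH 7 buffer–MeOH
Reagents that add atoms: none
Why: The α-chloroallylboration runs through a closed six-membered chair with the aldehyde residue equatorial and the C–Cl bond axial, so the chloride ends up cis to C9 (Z-alkenyl chloride) and the (R) boron-bearing carbon is relayed to (S)-C8 by 1,3-chirality transfer, which places C8 under reagent control.

Step 12
Reactants: 21 [(tert-butyldimethylsilyl)oxy]acetaldehyde; 22 ethyl 2-(triphenylphosphoranylidene)propanoate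
Product: 23 ethyl (2E)-4-[(tert-butyldimethylsilyl)oxy]-2-methylbut-2-enoate
Conditions: CH2Cl2, 23 °C
Reagents that add atoms: none
Why: The Wittig reaction of a stabilized, α-branched ylide is E-selective and gives the tiglate-type geometry of the side chain.

Step 13
Reactants: 23 ethyl (2E)-4-[(tert-butyldimethylsilyl)oxy]-2-methylbut-2-enoate
Product: 24 (2E)-4-[(tert-butyldimethylsilyl)oxy]-2-methylbut-2-enoic acid
Conditions: LiOH, THF–MeOH–H2O, 23 °C; then 1 M HCl to pH 4
Reagents that add atoms: lithium hydroxide [Li+].[OH-]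
Why: Saponification, under which the primary TBS ether and the E-alkene should be stable.

Step 14
Reactants: 20 homoallylic alcohol; 24 (2E)-4-[(tert-butyldimethylsilyl)oxy]-2-methylbut-2-enoic acid
Product: 26 (1S,3Z)-4-chloro-1-[(2R,3S,4S)-2-[(1Z)-2-{[(tert-butyldimethylsilyl)oxy]methyl}buta-1,3-dien-1-yl]-4-methyl-5-oxooxolan-3-yl]-3-methylbut-3-en-1-yl (2E)-4-[(tert-butyldimethylsilyl)oxy]-2-methylbut-2-enoate (seco ester), via mixed anhydride 25 (not isolated)
Conditions: 24, 2,4,6-Cl3C6H2COCl, Et3N, THF, 23 °C; then 20, DMAP, toluene, 23 °C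
Reagents that add atoms: none
Why: Yamaguchi esterification acylates hindered secondary alcohols at oxygen, so C8 is retained, and prompt capping of O8 removes any chance of lactone migration from O6 to O8.

Step 15
Reactants: 26 seco ester
Product: 28 15-O,4′-O-bis(tert-butyldimethylsilyl) ether of the target (1(10)Z,4Z,6R,7S,8S,11S macrocycle), via B-alkyl-9-BBN borane 27 (not isolated)
Conditions: 9-BBN (1.5 equiv), THF, 0 → 23 °C; H2O; then syringe-pump addition to Pd(OAc)2 (15 mol %), SPhos (30 mol %), K3PO4, THF–DMF–H2O, 40 °C, final 1 mM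
Reagents that add atoms: none
Why: 9-BBN adds only to the monosubstituted C2=C3 alkene of the diene with boron at C2, since the trisubstituted C4=C5, C1=C10 and enoate alkenes are far slower; base then forms the borate, zerovalent palladium inserts into the C1–Cl bond with retention, the alkyl group passes from boron to palladium and reductive elimination forges C1–C2. The closest known reaction type is the B-alkyl Suzuki–Miyaura macrocyclization. The ten-membered carbocycle closes end to end through an eleven-membered palladacycle, a macrocyclization rather than an exo or endo attack on a π bond. No stereocenter is created; the Z geometry at C1=C10 is carried over from the chloride and the C4=C5 geometry from the diene. The step needs ring closure to beat oligomerization and β-hydride elimination, which slow addition at high dilution, the cis placement of both arms on the lactone ring and the bulky electron-rich biarylphosphine should secure. The lactone, both esters and the silyl ethers should be inert to 9-BBN and to aqueous K3PO4 at 40 °C.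

Step 16
Reactants: 28 bis-silyl macrocycle
Product: 29 (1(10)Z,4Z,6R,7S,8S,11S)-15-hydroxy-8-{[(2E)-4-hydroxy-2-methylbut-2-enoyl]oxy}germacra-1(10),4-dien-12,6-olide (target)
Conditions: HF·pyridine, pyridine, THF, 0 → 23 °C
Reagents that add atoms: none
Why: Buffered fluoride desilylation frees both primary allylic alcohols without base, so C11, the esters and the acid-sensitive cyclodecadiene should be spared.

Compound list
1 | tert-butyldimethyl(prop-2-yn-1-yloxy)silane | C#CCO[Si](C)(C)C(C)(C)C | starting material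
2 | methyl 4-[(tert-butyldimethylsilyl)oxy]but-2-ynoate | COC(=O)C#CCO[Si](C)(C)C(C)(C)C | intermediate
3 | methyl (2Z)-3-{[(tert-butyldimethylsilyl)oxy]methyl}penta-2,4-dienoate | COC(=O)/C=C(/C=C)CO[Si](C)(C)C(C)(C)C | intermediate
4 | (2Z)-3-{[(tert-butyldimethylsilyl)oxy]methyl}penta-2,4-dien-1-ol | OC/C=C(/C=C)CO[Si](C)(C)C(C)(C)C | intermediate
5 | (2Z)-3-{[(tert-butyldimethylsilyl)oxy]methyl}penta-2,4-dienal | O=C/C=C(/C=C)CO[Si](C)(C)C(C)(C)C | intermediate
6 | dimethyl (2S)-2-methylbutanedioate | COC(=O)[C@@H](C)CC(=O)OC | starting material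
7 | (3S)-4-methoxy-3-methyl-4-oxobutanoic acid | COC(=O)[C@@H](C)CC(=O)O | intermediate
8 | (4R)-4-benzyl-1,3-thiazolidine-2-thione | S=C1N[C@H](Cc2ccccc2)CS1 | starting material
9 | methyl (2S)-4-[(4R)-4-benzyl-2-sulfanylidene-1,3-thiazolidin-3-yl]-2-methyl-4-oxobutanoate | COC(=O)[C@@H](C)CC(=O)N1[C@H](Cc2ccccc2)CSC1=S | intermediate
10 | methyl (2S,3R,4R,5Z)-3-[(4R)-4-benzyl-2-sulfanylidene-1,3-thiazolidine-3-carbonyl]-6-{[(tert-butyldimethylsilyl)oxy]methyl}-2-methyl-4-[(trimethylsilyl)oxy]octa-5,7-dienoate | O=C(N1[C@H](Cc2ccccc2)CSC1=S)[C@H]([C@H](C)C(=O)OC)[C@H](O[Si](C)(C)C)/C=C(/C=C)CO[Si](C)(C)C(C)(C)C | intermediate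
11 | methyl (2S,3R,4R,5Z)-3-[(4R)-4-benzyl-2-sulfanylidene-1,3-thiazolidine-3-carbonyl]-6-{[(tert-butyldimethylsilyl)oxy]methyl}-4-hydroxy-2-methylocta-5,7-dienoate | O=C(N1[C@H](Cc2ccccc2)CSC1=S)[C@H]([C@H](C)C(=O)OC)[C@H](O)/C=C(/C=C)CO[Si](C)(C)C(C)(C)C | intermediate
12 | all-cis lactone imide (name in step 7) | O=C(N1[C@H](Cc2ccccc2)CSC1=S)[C@H]1[C@@H](/C=C(/C=C)CO[Si](C)(C)C(C)(C)C)OC(=O)[C@H]1C | intermediate
13 | (2R,3R,4S)-2-[(1Z)-2-{[(tert-butyldimethylsilyl)oxy]methyl}buta-1,3-dien-1-yl]-4-methyl-5-oxooxolane-3-carbaldehyde | O=C[C@H]1[C@@H](/C=C(/C=C)CO[Si](C)(C)C(C)(C)C)OC(=O)[C@H]1C | intermediate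
14 | prop-1-en-2-ylboronic acid | CC(=C)B(O)O | starting material
15 | (1S,2S)-1,2-dicyclohexylethane-1,2-diol | O[C@@H](C1CCCCC1)[C@@H](O)C1CCCCC1 | starting material
16 | (4S,5S)-4,5-dicyclohexyl-2-(prop-1-en-2-yl)-1,3,2-dioxaborolane | CC(=C)B1O[C@@H](C2CCCCC2)[C@H](C2CCCCC2)O1 | intermediate
17 | lithium (4S,5S)-4,5-dicyclohexyl-2-(dichloromethyl)-2-(prop-1-en-2-yl)-1,3,2-dioxaborolan-2-uide | [Li+].C=C(C)[B-]1(C(Cl)Cl)O[C@@H](C2CCCCC2)[C@H](C2CCCCC2)O1 | intermediate
18 | (4S,5S)-2-[(1R)-1-chloro-2-methylprop-2-en-1-yl]-4,5-dicyclohexyl-1,3,2-dioxaborolane | C=C(C)[C@H](Cl)B1O[C@@H](C2CCCCC2)[C@H](C2CCCCC2)O1 | intermediate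
19 | O8-[(4S,5S)-4,5-dicyclohexyl-1,3,2-dioxaborolan-2-yl] borate ester of 20 | C/C(=C/Cl)C[C@@H]([C@H]1[C@@H](/C=C(/C=C)CO[Si](C)(C)C(C)(C)C)OC(=O)[C@H]1C)OB1O[C@@H](C2CCCCC2)[C@H](C2CCCCC2)O1 | intermediate
20 | (3S,4S,5R)-5-[(1Z)-2-{[(tert-butyldimethylsilyl)oxy]methyl}buta-1,3-dien-1-yl]-4-[(1S,3Z)-4-chloro-1-hydroxy-3-methylbut-3-en-1-yl]-3-methyloxolan-2-one | C/C(=C/Cl)C[C@@H]([C@H]1[C@@H](/C=C(/C=C)CO[Si](C)(C)C(C)(C)C)OC(=O)[C@H]1C)O | intermediate
21 | [(tert-butyldimethylsilyl)oxy]acetaldehyde | O=CCO[Si](C)(C)C(C)(C)C | starting material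
22 | ethyl 2-(triphenylphosphoranylidene)propanoate | CCOC(=O)C(C)=P(c1ccccc1)(c1ccccc1)c1ccccc1 | starting material
23 | ethyl (2E)-4-[(tert-butyldimethylsilyl)oxy]-2-methylbut-2-enoate | CCOC(=O)/C(C)=C/CO[Si](C)(C)C(C)(C)C | intermediate
24 | (2E)-4-[(tert-butyldimethylsilyl)oxy]-2-methylbut-2-enoic acid | OC(=O)/C(C)=C/CO[Si](C)(C)C(C)(C)C | intermediate
25 | (2E)-4-[(tert-butyldimethylsilyl)oxy]-2-methylbut-2-enoic 2,4,6-trichlorobenzoic anhydride | O=C(OC(=O)/C(C)=C/CO[Si](C)(C)C(C)(C)C)c1c(Cl)cc(Cl)cc1Cl | intermediate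
26 | seco ester (name in step 14) | C/C(=C/Cl)C[C@@H]([C@H]1[C@@H](/C=C(/C=C)CO[Si](C)(C)C(C)(C)C)OC(=O)[C@H]1C)OC(=O)/C(C)=C/CO[Si](C)(C)C(C)(C)C | intermediate
27 | C2-(9-borabicyclo[3.3.1]nonan-9-yl) borane from 26 | C/C(=C/Cl)C[C@@H]([C@H]1[C@@H](/C=C(/CCB2C3CCCC2CCC3)CO[Si](C)(C)C(C)(C)C)OC(=O)[C@H]1C)OC(=O)/C(C)=C/CO[Si](C)(C)C(C)(C)C | intermediate
28 | 15-O,4′-O-bis(tert-butyldimethylsilyl) ether of the target | C/C1=C/CC/C(CO[Si](C)(C)C(C)(C)C)=C/[C@H]2OC(=O)[C@@H](C)[C@H]2[C@@H](OC(=O)/C(C)=C/CO[Si](C)(C)C(C)(C)C)C1 | intermediate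
29 | (1(10)Z,4Z,6R,7S,8S,11S)-15-hydroxy-8-{[(2E)-4-hydroxy-2-methylbut-2-enoyl]oxy}germacra-1(10),4-dien-12,6-olide | C/C1=C/CC/C(CO)=C/[C@H]2OC(=O)[C@@H](C)[C@H]2[C@@H](OC(=O)/C(C)=C/CO)C1 | target

Total step count: 16. Longest linear sequence: 10 steps (1, 2, 3, 4, 7, 8, 11, 14, 15, 16).

Steps most likely to fail

Step 15. Slow insertion of palladium into the alkenyl chloride may let several processes outrun ring closure: oligomerization, protodeboronation, β-hydride elimination back to the diene, or ionization of the allylic C6–O bond. The fallback sets out from 26. Borane 27 would be oxidized with NaBO3·4H2O to the C2 primary alcohol F1. An Appel reaction (I2, PPh3, imidazole) would convert this into the C2 primary iodide F2. Zinc dust with LiCl in THF would then give the alkylzinc iodide F3, the alkenyl chloride being inert to zinc. F3 would be cyclized by an intramolecular Negishi coupling with Pd(P(t-Bu)3)2 under high dilution, which rejoins the route at 28.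

Step 11. Sluggish addition to the crowded formyl group may leave time for C7 to epimerize and relieve the all-cis strain, and the facial and Z/E selectivity may erode. The fallback sets out from 10, isolated from step 7 by a buffered, non-acidic work-up, so that C7 sits in an unstrained open chain. DIBAL-H at −78 °C would give the acyclic aldehyde F4. Chloroallylboration with 18 would give the acyclic homoallylic alcohol F5, and immediate Yamaguchi esterification with 24 would give the acyclic ester F6. PPTS in MeOH–CH2Cl2 would then remove the trimethylsilyl group and close the lactone, which rejoins the route at 26.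

Step 7. Vinylogous enolization and silylation of the dienal at C15 by Et3N and TMSCl, low turnover of the magnesium catalyst, or reversal of the aldol addition may spoil conversion and facial selectivity. The fallback sets out from 7 and replaces soft enolization with a preformed boron enolate under substrate control. DCC coupling with 2-methylpropane-2-thiol would give the S-tert-butyl thioester F7. Bu2BOTf and i-Pr2NEt at −78 °C would form its E(O)-boron enolate. Addition of 5 through a closed chair, anti to the CO2Me group at C11, followed by oxidative work-up would give the anti-aldol thioester F8. PPTS would close it to the lactone thioester F9, and DIBAL-H at −78 °C would rejoin the route at 13.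

Further compounds
F1 | step 15 | C2 primary alcohol from hydroboration–oxidation of 26 | C/C(=C/Cl)C[C@@H]([C@H]1[C@@H](/C=C(/CCO)CO[Si](C)(C)C(C)(C)C)OC(=O)[C@H]1C)OC(=O)/C(C)=C/CO[Si](C)(C)C(C)(C)C
F2 | step 15 | C2 primary iodide | C/C(=C/Cl)C[C@@H]([C@H]1[C@@H](/C=C(/CCI)CO[Si](C)(C)C(C)(C)C)OC(=O)[C@H]1C)OC(=O)/C(C)=C/CO[Si](C)(C)C(C)(C)C
F3 | step 15 | C2 alkylzinc iodide | C/C(=C/Cl)C[C@@H]([C@H]1[C@@H](/C=C(/CC[Zn]I)CO[Si](C)(C)C(C)(C)C)OC(=O)[C@H]1C)OC(=O)/C(C)=C/CO[Si](C)(C)C(C)(C)C
F4 | step 11 | methyl (2S,3R,4R,5Z)-6-{[(tert-butyldimethylsilyl)oxy]methyl}-3-formyl-2-methyl-4-[(trimethylsilyl)oxy]octa-5,7-dienoate | O=C[C@H]([C@H](C)C(=O)OC)[C@H](O[Si](C)(C)C)/C=C(/C=C)CO[Si](C)(C)C(C)(C)C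
F5 | step 11 | acyclic (8S,Z)-chloro homoallylic alcohol | C/C(=C/Cl)C[C@@H]([C@H]([C@H](C)C(=O)OC)[C@H](O[Si](C)(C)C)/C=C(/C=C)CO[Si](C)(C)C(C)(C)C)O
F6 | step 11 | acyclic O8 ester with 24 | C/C(=C/Cl)C[C@@H]([C@H]([C@H](C)C(=O)OC)[C@H](O[Si](C)(C)C)/C=C(/C=C)CO[Si](C)(C)C(C)(C)C)OC(=O)/C(C)=C/CO[Si](C)(C)C(C)(C)C
F7 | step 7 | methyl (2S)-4-(tert-butylsulfanyl)-2-methyl-4-oxobutanoate | COC(=O)[C@@H](C)CC(=O)SC(C)(C)C
F8 | step 7 | anti-aldol S-tert-butyl thioester | CC(C)(C)SC(=O)[C@H]([C@H](C)C(=O)OC)[C@H](O)/C=C(/C=C)CO[Si](C)(C)C(C)(C)C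
F9 | step 7 | all-cis lactone S-tert-butyl thioester | CC(C)(C)SC(=O)[C@H]1[C@@H](/C=C(/C=C)CO[Si](C)(C)C(C)(C)C)OC(=O)[C@H]1C
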